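## Retrosynthetic overview

1. Target ⇒ (bis-sulfation; oxidative demethylation and reduction) dimethyl ether 27 ⇒ ring A (C1–C5, C10) annulated last onto the C10 ketone 21 with mesityl oxide. Locants: distal decalin C1–C10 (ring A = C1–C5/C10, ring B = C5–C10, C17 and C20 = methyls on C8 and C9); tether C11–C12; proximal decalin C1'–C10', benzylic C11'.
2. 21 ⇒ tertiary allylic alcohol 19: ring B is carried as the cyclopentane C10–C8–C7–C6–C5 and enlarged by insertion of C9 (cobalt-hydride HAT, radical–polar crossover, semipinacol shift of C8 from C10 to C9). Enabling feature: quaternary C9 (C20 methyl, C11 tether) lies between sp2 C10 and the C8 methine, so C10(=O)–C9–C8 of ring B is a 2,2,3-trisubstituted cyclohexanone (semipinacol) retron.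
3. 19 ⇒ α-hydroxy ketone 18 ⇒ cyclopentenyl ketone 16 (asymmetric methyl conjugate addition sets C8, enolate hydroxylation sets the C10 carbinol, methylenation brings C20) ⇒ acid 14 + 1-iodocyclopentene.
4. 14 ⇒ aldehyde 11 (aryl addition, benzylic deoxygenation) ⇒ Diels–Alder of diene 7 with (E)-but-2-enal (bonds C7'–C8' and C9'–C10'), then C9' methylation; 7 ⇐ keto ester 5 (chiral-imine Michael addition of 2-methylcyclohexanone to methyl acrylate sets C4' and supplies C12, C11, C9).
5. Ring order: proximal cyclohexane (purchased) → proximal cyclohexene (Diels–Alder) → arene attached → cyclopentane attached → ring B by 5→6 ring expansion → ring A by annulation.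

Key step: step 12

## Remarks

- Abbreviations in names: Ar = 2,5-dimethoxyphenyl; Dec = (1S,4aS,5R,6R)-5-(ArCH2)-1,5,6-trimethyl-1,2,3,4,4a,5,6,7-octahydronaphthalen-1-yl, the proximal decalin bound through its quaternary C4'.
- Assumption: the target is taken as the free bis(hydrogen sulfate) as drawn; it is liberated on an acid-form resin in the last step and is best stored as its disodium salt.
- The minor enantiomer carried from step 2 becomes a diastereomer after the ligand-controlled step 10 and should be removable there by chromatography.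

## Route

Step 1
Reactants: 1 2-methylcyclohexan-1-one; 2 (R)-1-phenylethan-1-amine
Product: 3 N-[(1R)-1-phenylethyl]-2-methylcyclohexan-1-imine
Conditions: TsOH (cat.), toluene, reflux, Dean–Stark
Reagents that add atoms: (R)-1-phenylethan-1-amine (2), C[C@@H](N)c1ccccc1
Why: Acid-catalysed imine condensation with azeotropic removal of water; the ring α-centre stays racemic because it is erased by tautomerisation in step 2.

Step 2
Reactants: 3 N-[(1R)-1-phenylethyl]-2-methylcyclohexan-1-imine; 4 methyl prop-2-enoate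
Product: 5 methyl 3-[(1S)-1-methyl-2-oxocyclohexyl]propanoate
Conditions: 4 (1.3 equiv), THF, 25 °C; then 10% aq AcOH, 25 °C
Reagents that add atoms: methyl prop-2-enoate (4), C=CC(=O)OC; water, O
Why: Asymmetric Michael addition of the chiral imine through its more substituted secondary enamine tautomer (aza-ene-like chair transition state with internal N–H transfer), in which the 1-phenylethyl group blocks one enamine face so that the quaternary C4' should form as (S), followed by mild acid hydrolysis to the ketone and the auxiliary.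

Step 3
Reactants: 5 methyl 3-[(1S)-1-methyl-2-oxocyclohexyl]propanoate
Product: 6 methyl 3-[(1S)-1-methyl-2-{[(trifluoromethyl)sulfonyl]oxy}cyclohex-2-en-1-yl]propanoate
Conditions: LiN(i-Pr)2, THF, −78 °C; PhNTf2, −78 → 0 °C
Reagents that add atoms: N-phenylbis(trifluoromethanesulfonimide), O=S(=O)(N(c1ccccc1)S(=O)(=O)C(F)(F)F)C(F)(F)F
Why: Kinetic enolisation can occur only on the CH2 side of the ketone (the other α-carbon is quaternary and the ketone is far more acidic than the ester), and O-triflation gives the vinyl triflate regiospecifically without touching C4'.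

Step 4
Reactants: 6 methyl 3-[(1S)-1-methyl-2-{[(trifluoromethyl)sulfonyl]oxy}cyclohex-2-en-1-yl]propanoate
Product: 7 methyl 3-[(1S)-2-ethenyl-1-methylcyclohex-2-en-1-yl]propanoate
Conditions: tributyl(ethenyl)stannane, Pd(PPh3)4 (3 mol %), LiCl, THF, reflux
Reagents that add atoms: tributyl(ethenyl)stannane, C=C[Sn](CCCC)(CCCC)CCCC
Why: Stille cross-coupling of the vinyl triflate (LiCl-assisted transmetalation) installs the vinyl group and thereby the diene C7'=C6'–C5'=C10' with no new stereocentre.

Step 5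
Reactants: 7 methyl 3-[(1S)-2-ethenyl-1-methylcyclohex-2-en-1-yl]propanoate; 8 (E)-but-2-enal
Product: 9 methyl 3-[(1S,4aS,5S,6R)-5-formyl-1,6-dimethyl-1,2,3,4,4a,5,6,7-octahydronaphthalen-1-yl]propanoate
Conditions: Me2AlCl (0.5 equiv), CH2Cl2, −78 → −30 °C
Reagents that add atoms: (E)-but-2-enal (8), C/C=C/C=O
Why: Lewis-acid-promoted Diels–Alder reaction in which the formyl-bearing carbon bonds to the substituted diene terminus C10' ("ortho" orientation), the E-dienophile fixes CHO trans to the C8' methyl, the endo transition state places H-9' and the C8' methyl cis to H-10', and the dienophile should approach anti to the pseudoaxial ester chain on C4' (the larger C4' substituent escaping A(1,2) strain with the vinyl group), which sets C8' and C10' relative to C4'.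

Step 6
Reactants: 9 methyl 3-[(1S,4aS,5S,6R)-5-formyl-1,6-dimethyl-1,2,3,4,4a,5,6,7-octahydronaphthalen-1-yl]propanoate
Product: 10 methyl 3-[(1S,4aR,5R,6R)-5-formyl-1,5,6-trimethyl-1,2,3,4,4a,5,6,7-octahydronaphthalen-1-yl]propanoate
Conditions: KOt-Bu (1.05 equiv), THF, −20 → 0 °C; MeI
Reagents that add atoms: iodomethane, CI
Why: α-Alkylation of the aldehyde potassium enolate (C9' becomes planar, so its endo/exo origin is irrelevant) in which MeI should enter anti to the vicinal C8' methyl, held pseudoaxial by A(1,3) strain with the exocyclic enolate, giving quaternary C9' with CHO cis to the C8' methyl and to H-10'.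

Step 7
Reactants: 10 methyl 3-[(1S,4aR,5R,6R)-5-formyl-1,5,6-trimethyl-1,2,3,4,4a,5,6,7-octahydronaphthalen-1-yl]propanoate
Product: 11 3-[(1S,4aR,5R,6R)-5-formyl-1,5,6-trimethyl-1,2,3,4,4a,5,6,7-octahydronaphthalen-1-yl]propanoic acid
Conditions: LiOH, THF/MeOH/H2O, 25 °C; aq HCl
Reagents that add atoms: lithium hydroxide, [Li+].[OH-]
Why: Saponification so that the chain terminus is carried as an inert carboxylate through the organolithium and dissolving-metal step that follows; the aldehyde has no α-hydrogen and no stereocentre is touched.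

Step 8
Reactants: 11 3-[(1S,4aR,5R,6R)-5-formyl-1,5,6-trimethyl-1,2,3,4,4a,5,6,7-octahydronaphthalen-1-yl]propanoic acid; 12 2-bromo-1,4-dimethoxybenzene
Product: 14 3-(Dec)propanoic acid, via dilithium alkoxide carboxylate 13 (not isolated)
Conditions: 12, n-BuLi, THF, −78 °C (2.1 equiv ArLi); 11, −78 °C; then Li, NH3(l)/THF, −78 °C; NH4Cl; aq HCl
Reagents that add atoms: 2-bromo-1,4-dimethoxybenzene (12), COc1ccc(OC)c(Br)c1, used as (2,5-dimethoxyphenyl)lithium, [Li]c1cc(OC)ccc1OC
Why: Tandem 1,2-addition and reductive deoxygenation, in which the first equivalent of aryllithium deprotonates the acid, the second adds to the neopentyl aldehyde, and the benzylic alkoxide is cleaved by Li/NH3 on NH4Cl quench (benzylic C–O hydrogenolysis under Birch-type conditions, carboxylate and isolated alkene being inert), so the carbinol centre is erased and C11' becomes CH2.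

Step 9
Reactants: 14 3-(Dec)propanoic acid; 15 1-iodocyclopent-1-ene
Product: 16 1-(cyclopent-1-en-1-yl)-3-(Dec)propan-1-one
Conditions: 15, t-BuLi (2 equiv per 15), Et2O, −78 °C; then 14 in THF (2.2 equiv alkenyllithium), −78 → 0 °C; aq NH4Cl
Reagents that add atoms: 1-iodocyclopent-1-ene (15), IC1=CCCC1, used as cyclopent-1-en-1-yllithium, [Li]C1=CCCC1
Why: Ketone synthesis from a lithium carboxylate and an organolithium, in which the stable dilithio gem-diolate prevents over-addition and collapses on work-up to the cyclopentenyl ketone, bringing in C5–C8 and C10 with no new stereocentre.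

Step 10
Reactants: 16 1-(cyclopent-1-en-1-yl)-3-(Dec)propan-1-one
Product: 18 1-[(1S,2S)-1-hydroxy-2-methylcyclopentyl]-3-(Dec)propan-1-one, via bromomagnesium enolate 17 (not isolated)
Conditions: MeMgBr, CuBr·SMe2 (5 mol %), 1-[2-(diphenylphosphino)ferrocenyl]ethyldicyclohexylphosphine (Josiphos, 6 mol %; whichever enantiomer delivers (S)-C8), t-BuOMe, −78 °C; then 2-(phenylsulfonyl)-3-phenyloxaziridine, THF, −78 → −20 °C; aq NH4Cl
Reagents that add atoms: methylmagnesium bromide, C[Mg]Br; 2-(phenylsulfonyl)-3-phenyloxaziridine, O=S(=O)(N1OC1c1ccccc1)c1ccccc1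
Why: Copper-catalysed asymmetric conjugate addition of MeMgBr (ligand control of the enone face, the resident stereocentres being remote) sets C8 as (S), and electrophilic hydroxylation of the regiodefined tetrasubstituted enolate by the N-sulfonyloxaziridine should occur anti to the new methyl (kept pseudoaxial by A(1,3) strain), so the C10 hydroxyl is trans and the acyl group cis to the C8 methyl.

Step 11
Reactants: 18 1-[(1S,2S)-1-hydroxy-2-methylcyclopentyl]-3-(Dec)propan-1-one
Product: 19 (1S,2S)-1-[4-(Dec)but-1-en-2-yl]-2-methylcyclopentan-1-ol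
Conditions: Zn, CH2Br2, TiCl4, THF/CH2Cl2, 0 → 25 °C
Reagents that add atoms: dibromomethane, BrCBr
Why: Non-basic Zn/CH2Br2/TiCl4 carbonyl methylenation of the hindered ketone, chosen because it tolerates the free tertiary α-hydroxyl and avoids base-induced α-ketol rearrangement; C8 and C10 are untouched and the new CH2 is the future C20.

Step 12
Reactants: 19 (1S,2S)-1-[4-(Dec)but-1-en-2-yl]-2-methylcyclopentan-1-ol
Product: 21 (2R,3S)-2-[2-(Dec)ethyl]-2,3-dimethylcyclohexan-1-one, via tertiary C9 carbocation equivalent 20 (not isolated)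
Conditions: [N,N′-bis(3,5-di-tert-butylsalicylidene)cyclohexane-1,2-diaminato]cobalt (Co(salen), 5 mol %), 1-fluoro-2,4,6-trimethylpyridinium triflate (15 mol %), PhSiH3 (15 mol %), acetone, 0 → 25 °C
Reagents that add atoms: none
Why: A cobalt hydride generated from the Co(salen) complex, the N-fluoropyridinium oxidant and PhSiH3 transfers a hydrogen atom to the CH2 terminus of the 1,1-disubstituted alkene (Markovnikov HAT), and the tertiary C9 radical is captured and oxidised at cobalt to the carbocation equivalent 20, which sits next to the C10 carbinol. A 1,2-shift of C8 from C10 to C9 with formation of the C10 carbonyl (semipinacol rearrangement) then inserts C9 into the cyclopentane C10–C8–C7–C6–C5, so that ring B (C5–C10) is formed by a 5→6 ring expansion and not by a cyclisation, together with the quaternary C9, the C20 methyl (former CH2 plus H) and the ketone that ring A needs. The closest known reaction types are the Co(salen)-catalysed HAT-initiated radical–polar crossover semipinacol rearrangement of tertiary allylic alcohols and the cationic ring expansion of 1-alkenylcycloalkanols. C8 migrates with retention, and C9 is set by the reacting rotamer, in which the C10–C8 bond is aligned with the vacant C9 orbital, the bulky C11 tether lies next to the small hydroxyl and the new methyl lies over the ring CH2 (C5); because the C8 methyl is cis to the alkenyl group (step 10), this rotamer should deliver the C20 and C17 methyls cis, i.e. (2R,3S) in 21. The step needs migration of the secondary C8 in preference to the primary C5, which the higher migratory aptitude of the more substituted carbon should secure, and HAT only at the unhindered 1,1-disubstituted alkene, which the shielding of the C5'=C6' alkene by quaternary C4' should secure.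

Step 13
Reactants: 21 (2R,3S)-2-[2-(Dec)ethyl]-2,3-dimethylcyclohexan-1-one
Product: 22 {[(5S,6R)-6-[2-(Dec)ethyl]-5,6-dimethylcyclohex-1-en-1-yl]oxy}trimethylsilane
Conditions: LiN(i-Pr)2, THF, −78 °C; Me3SiCl, −78 → 0 °C
Reagents that add atoms: chlorotrimethylsilane, C[Si](C)(C)Cl
Why: Deprotonation can occur only at C5 (C9 is quaternary) and O-silylation gives a single regioisomeric silyl enol ether with no stereocentre affected.

Step 14
Reactants: 22 {[(5S,6R)-6-[2-(Dec)ethyl]-5,6-dimethylcyclohex-1-en-1-yl]oxy}trimethylsilane; 23 4-methylpent-3-en-2-one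
Product: 24 (2R,3S)-2-[2-(Dec)ethyl]-2,3-dimethyl-6-(2-methyl-4-oxopentan-2-yl)cyclohexan-1-one (C5 epimers)
Conditions: TiCl4 (1.1 equiv), CH2Cl2, −78 °C; H2O
Reagents that add atoms: 4-methylpent-3-en-2-one (23), CC(=O)C=C(C)C
Why: Mukaiyama–Michael addition in which C5 of the silyl enol ether attacks the β,β-disubstituted carbon of TiCl4-activated mesityl oxide, forming the C5–C4 bond and the gem-dimethyl quaternary C4; C5 forms as an epimeric mixture that is corrected in step 15.

Step 15
Reactants: 24 (2R,3S)-2-[2-(Dec)ethyl]-2,3-dimethyl-6-(2-methyl-4-oxopentan-2-yl)cyclohexan-1-one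
Product: 25 (4aR,7S,8R)-8-[2-(Dec)ethyl]-4,4,7,8-tetramethyl-4,4a,5,6,7,8-hexahydronaphthalen-2(3H)-one
Conditions: KOH, MeOH, 65 °C
Reagents that add atoms: none
Why: Intramolecular aldol condensation (methyl-ketone carbon C1 onto the C10 carbonyl, the only six-membered mode) closes ring A and fixes the alkene as C1=C10 by conjugation, while C5, now the epimerisable γ-position of the enone, should equilibrate through the dienolate to the epimer with H-5 cis to the C9 and C8 methyls, whose ring B chair keeps the C11 tether and the C8 methyl equatorial.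

Step 16
Reactants: 25 (4aR,7S,8R)-8-[2-(Dec)ethyl]-4,4,7,8-tetramethyl-4,4a,5,6,7,8-hexahydronaphthalen-2(3H)-one
Product: 26 ethane-1,2-diyl dithioketal of 25 (spiro-1,3-dithiolane at C2)
Conditions: HS(CH2)2SH, Zn(OTf)2 (10 mol %), CH2Cl2, 25 °C
Reagents that add atoms: ethane-1,2-dithiol, SCCS
Why: Lewis-acid-catalysed dithioketalisation of the unhindered C2 carbonyl; the fully substituted β-carbon C10 should not take up thiol in a conjugate sense and the double bond stays at C1=C10.

Step 17
Reactants: 26 ethane-1,2-diyl dithioketal of 25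
Product: 27 (1R,2R,5S,8aS)-1-(ArCH2)-1,2,5-trimethyl-5-{2-[(1R,2S,4aR)-1,2,5,5-tetramethyl-1,2,3,4,4a,5,6,7-octahydronaphthalen-1-yl]ethyl}-1,2,3,5,6,7,8,8a-octahydronaphthalene
Conditions: Raney Ni (W-2, acetone-deactivated), EtOH, 60 °C
Reagents that add atoms: none
Why: Mozingo desulfurisation cleaves both C–S bonds to give the C2 methylene, the hindered trisubstituted alkenes being expected to resist the deactivated catalyst, so no stereocentre changes.

Step 18
Reactants: 27 dimethyl ether of the target's hydroquinone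
Product: 29 benzene-1,4-diol corresponding to 27, via benzoquinone 28 (not isolated)
Conditions: (NH4)2Ce(NO3)6 (2.5 equiv), MeCN/H2O, 0 °C; then Na2S2O4, Et2O/H2O, 25 °C, argon
Reagents that add atoms: water, O
Why: Oxidative demethylation of the hydroquinone dimethyl ether by (NH4)2Ce(NO3)6 gives the quinone (new carbonyl oxygens from water) without the strong acids that would isomerise the alkenes, and dithionite reduces it to the air-sensitive hydroquinone, which is used at once.

Step 19
Reactants: 29 hydroquinone of the target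
Product: 30 target
Conditions: SO3·pyridine (6 equiv), pyridine, 50 °C; then sulfonic acid resin (H+ form), MeOH, 0 °C
Reagents that add atoms: sulfur trioxide–pyridine complex, [O-]S(=O)(=O)[n+]1ccccc1
Why: O-Sulfation of both phenols with the SO3–pyridine complex and exchange of the pyridinium counter-ions on acid-form resin gives the bis(hydrogen sulfate) with no effect on the stereocentres.

## Compound list

1 | 2-methylcyclohexan-1-one (racemic) | CC1CCCCC1=O | starting material
2 | (R)-1-phenylethan-1-amine | C[C@@H](N)c1ccccc1 | starting material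
3 | N-[(1R)-1-phenylethyl]-2-methylcyclohexan-1-imine (ring C2 epimers) | CC1CCCCC1=N[C@H](C)c1ccccc1 | intermediate
4 | methyl prop-2-enoate | C=CC(=O)OC | starting material
5 | methyl 3-[(1S)-1-methyl-2-oxocyclohexyl]propanoate | O=C1CCCC[C@@]1(C)CCC(=O)OC | intermediate
6 | methyl 3-[(1S)-1-methyl-2-{[(trifluoromethyl)sulfonyl]oxy}cyclohex-2-en-1-yl]propanoate | FC(F)(F)S(=O)(=O)OC1=CCCC[C@@]1(C)CCC(=O)OC | intermediate
7 | methyl 3-[(1S)-2-ethenyl-1-methylcyclohex-2-en-1-yl]propanoate | C=CC1=CCCC[C@@]1(C)CCC(=O)OC | intermediate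
8 | (E)-but-2-enal | C/C=C/C=O | starting material
9 | methyl 3-[(1S,4aS,5S,6R)-5-formyl-1,6-dimethyl-1,2,3,4,4a,5,6,7-octahydronaphthalen-1-yl]propanoate | C[C@@H]1CC=C2[C@@H](CCC[C@@]2(C)CCC(=O)OC)[C@H]1C=O | intermediate
10 | methyl 3-[(1S,4aR,5R,6R)-5-formyl-1,5,6-trimethyl-1,2,3,4,4a,5,6,7-octahydronaphthalen-1-yl]propanoate | C[C@@H]1CC=C2[C@@H](CCC[C@@]2(C)CCC(=O)OC)[C@]1(C)C=O | intermediate
11 | 3-[(1S,4aR,5R,6R)-5-formyl-1,5,6-trimethyl-1,2,3,4,4a,5,6,7-octahydronaphthalen-1-yl]propanoic acid | C[C@@H]1CC=C2[C@@H](CCC[C@@]2(C)CCC(=O)O)[C@]1(C)C=O | intermediate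
12 | 2-bromo-1,4-dimethoxybenzene | COc1ccc(OC)c(Br)c1 | starting material
13 | dilithium salt of the benzylic alkoxide carboxylate from ArLi addition to 11 (carbinol epimers) | C[C@@H]1CC=C2[C@@H](CCC[C@@]2(C)CCC(=O)[O-])[C@]1(C)C([O-])c1cc(OC)ccc1OC.[Li+].[Li+] | intermediate
14 | 3-(Dec)propanoic acid | C[C@@H]1CC=C2[C@@H](CCC[C@@]2(C)CCC(=O)O)[C@]1(C)Cc1cc(OC)ccc1OC | intermediate
15 | 1-iodocyclopent-1-ene | IC1=CCCC1 | starting material
16 | 1-(cyclopent-1-en-1-yl)-3-(Dec)propan-1-one | C[C@@H]1CC=C2[C@@H](CCC[C@@]2(C)CCC(=O)C3=CCCC3)[C@]1(C)Cc1cc(OC)ccc1OC | intermediate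
17 | bromomagnesium enolate of 1-[(2S)-2-methylcyclopentyl]-3-(Dec)propan-1-one (exocyclic C9=C10) | C[C@@H]1CC=C2[C@@H](CCC[C@@]2(C)CCC(O[Mg]Br)=C3CCC[C@@H]3C)[C@]1(C)Cc1cc(OC)ccc1OC | intermediate
18 | 1-[(1S,2S)-1-hydroxy-2-methylcyclopentyl]-3-(Dec)propan-1-one | C[C@@H]1CC=C2[C@@H](CCC[C@@]2(C)CCC(=O)[C@]3(O)CCC[C@@H]3C)[C@]1(C)Cc1cc(OC)ccc1OC | intermediate
19 | (1S,2S)-1-[4-(Dec)but-1-en-2-yl]-2-methylcyclopentan-1-ol | C[C@@H]1CC=C2[C@@H](CCC[C@@]2(C)CCC(=C)[C@]3(O)CCC[C@@H]3C)[C@]1(C)Cc1cc(OC)ccc1OC | intermediate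
20 | 2-[(1R,2S)-1-hydroxy-2-methylcyclopentyl]-4-(Dec)butan-2-ylium (cobalt-bound C9 cation equivalent) | C[C@@H]1CC=C2[C@@H](CCC[C@@]2(C)CC[C+](C)[C@]3(O)CCC[C@@H]3C)[C@]1(C)Cc1cc(OC)ccc1OC | intermediate
21 | (2R,3S)-2-[2-(Dec)ethyl]-2,3-dimethylcyclohexan-1-one | C[C@@H]1CC=C2[C@@H](CCC[C@@]2(C)CC[C@@]3(C)C(=O)CCC[C@@H]3C)[C@]1(C)Cc1cc(OC)ccc1OC | intermediate
22 | {[(5S,6R)-6-[2-(Dec)ethyl]-5,6-dimethylcyclohex-1-en-1-yl]oxy}trimethylsilane | C[C@@H]1CC=C2[C@@H](CCC[C@@]2(C)CC[C@@]3(C)C(O[Si](C)(C)C)=CCC[C@@H]3C)[C@]1(C)Cc1cc(OC)ccc1OC | intermediate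
23 | 4-methylpent-3-en-2-one | CC(=O)C=C(C)C | starting material
24 | (2R,3S)-2-[2-(Dec)ethyl]-2,3-dimethyl-6-(2-methyl-4-oxopentan-2-yl)cyclohexan-1-one (C5 epimers) | C[C@@H]1CC=C2[C@@H](CCC[C@@]2(C)CC[C@@]3(C)C(=O)C(C(C)(C)CC(C)=O)CC[C@@H]3C)[C@]1(C)Cc1cc(OC)ccc1OC | intermediate
25 | (4aR,7S,8R)-8-[2-(Dec)ethyl]-4,4,7,8-tetramethyl-4,4a,5,6,7,8-hexahydronaphthalen-2(3H)-one | C[C@@H]1CC=C2[C@@H](CCC[C@@]2(C)CC[C@@]3(C)C4=CC(=O)CC(C)(C)[C@H]4CC[C@@H]3C)[C@]1(C)Cc1cc(OC)ccc1OC | intermediate
26 | ethane-1,2-diyl dithioketal of 25 (spiro-1,3-dithiolane at C2, stereocentres as in 25) | C[C@@H]1CC=C2[C@@H](CCC[C@@]2(C)CC[C@@]3(C)C4=CC5(SCCS5)CC(C)(C)[C@H]4CC[C@@H]3C)[C@]1(C)Cc1cc(OC)ccc1OC | intermediate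
27 | (1R,2R,5S,8aS)-1-[(2,5-dimethoxyphenyl)methyl]-1,2,5-trimethyl-5-{2-[(1R,2S,4aR)-1,2,5,5-tetramethyl-1,2,3,4,4a,5,6,7-octahydronaphthalen-1-yl]ethyl}-1,2,3,5,6,7,8,8a-octahydronaphthalene | C[C@@H]1CC=C2[C@@H](CCC[C@@]2(C)CC[C@@]3(C)C4=CCCC(C)(C)[C@H]4CC[C@@H]3C)[C@]1(C)Cc1cc(OC)ccc1OC | intermediate
28 | 2-substituted cyclohexa-2,5-diene-1,4-dione corresponding to 27 (quinone) | C[C@@H]1CC=C2[C@@H](CCC[C@@]2(C)CC[C@@]3(C)C4=CCCC(C)(C)[C@H]4CC[C@@H]3C)[C@]1(C)CC1=CC(=O)C=CC1=O | intermediate
29 | 2-substituted benzene-1,4-diol corresponding to 27 | C[C@@H]1CC=C2[C@@H](CCC[C@@]2(C)CC[C@@]3(C)C4=CCCC(C)(C)[C@H]4CC[C@@H]3C)[C@]1(C)Cc1cc(O)ccc1O | intermediate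
30 | benzene-1,4-diyl bis(hydrogen sulfate) of 29 | C[C@@H]1CC=C2[C@@H](CCC[C@@]2(C)CC[C@@]2(C)C3=CCCC(C)(C)[C@H]3CC[C@@H]2C)[C@]1(C)Cc1cc(OS(=O)(=O)O)ccc1OS(=O)(=O)O | target

## Step count and risks

Total step count: 19. Longest linear sequence: 19 (fully linear from 2-methylcyclohexanone).

Steps most likely to fail:

Step 12. The primary C5 may migrate instead of C8, the C10 hydroxyl may close onto the C9 cation equivalent to give a spiro-oxirane, a proton may be lost to give a diene, or a weak rotamer bias may erode the configuration at C9. Fallback, setting out from 19: Mukaiyama hydration of the 1,1-disubstituted alkene (Co(acac)2, PhSiH3, O2, THF/i-PrOH) should give the vicinal diol F1. A pinacol rearrangement with BF3·OEt2 (CH2Cl2, −78 °C) then ionises the acyclic tertiary C9–OH and shifts C8 through the same cation and the same rotamer preference, which comes back to the route at 21.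

Step 5. Facial discrimination between the methyl and the ester-chain faces of the diene may be poor (two similar alkyl groups on C4'), the ortho regioselectivity may erode, and the diene may oligomerise under the Lewis acid. Fallback, setting out from 7: an auxiliary-controlled Diels–Alder reaction with (R)-4-benzyl-3-[(E)-but-2-enoyl]-1,3-oxazolidin-2-one and Et2AlCl (CH2Cl2, −78 → −30 °C), in which the chelated s-cis dienophile is shielded by the benzyl group, should give the N-acyl oxazolidinone adduct F2. Cleavage with EtSLi (THF, 0 °C) gives the S-ethyl thioester F3 and returns the auxiliary. Reduction of the thioester with Et3SiH and Pd/C (acetone, 25 °C) leaves the methyl ester untouched and comes back to the route at 9.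

Step 15. The aldol addition to the doubly flanked C10 carbonyl may be slow or reversible, with retro-Michael loss of mesityl oxide under base; the later desulfurisation (step 17) may also shift the C1=C10 alkene. Fallback, setting out from 22: a Mukaiyama aldol reaction with acetone (TiCl4, CH2Cl2, −78 °C) gives the β-hydroxy ketone F4. Dehydration (SOCl2, pyridine, 0 °C; then DBU) gives the isopropylidene ketone F5. Copper-catalysed conjugate addition of [2-(1,3-dioxolan-2-yl)ethyl]magnesium bromide (CuBr·SMe2, THF, −30 °C) builds quaternary C4 and, after equilibration of C5 with DBU, gives the dioxolane ketone F6. Acetal hydrolysis (pyridinium tosylate, acetone/H2O, 50 °C) gives the keto aldehyde F7. An intramolecular McMurry coupling (TiCl3, Zn–Cu couple, DME, reflux) forms C1=C10 regiospecifically with no C2 oxygen to remove, and comes back to the route at 27.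

## Further compounds

F1 | step 12 | (1S,2S)-1-[4-(Dec)-2-hydroxybutan-2-yl]-2-methylcyclopentan-1-ol (carbinol C9 epimers) | C[C@@H]1CC=C2[C@@H](CCC[C@@]2(C)CCC(C)(O)[C@]3(O)CCC[C@@H]3C)[C@]1(C)Cc1cc(OC)ccc1OC
F2 | step 5 | methyl 3-[(1S,4aS,5S,6R)-5-{[(4R)-4-benzyl-2-oxo-1,3-oxazolidin-3-yl]carbonyl}-1,6-dimethyl-1,2,3,4,4a,5,6,7-octahydronaphthalen-1-yl]propanoate | C[C@@H]1CC=C2[C@@H](CCC[C@@]2(C)CCC(=O)OC)[C@H]1C(=O)N1C(=O)OC[C@H]1Cc1ccccc1
F3 | step 5 | methyl 3-[(1S,4aS,5S,6R)-5-[(ethylsulfanyl)carbonyl]-1,6-dimethyl-1,2,3,4,4a,5,6,7-octahydronaphthalen-1-yl]propanoate | C[C@@H]1CC=C2[C@@H](CCC[C@@]2(C)CCC(=O)OC)[C@H]1C(=O)SCC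
F4 | step 15 | (2R,3S)-2-[2-(Dec)ethyl]-6-(2-hydroxypropan-2-yl)-2,3-dimethylcyclohexan-1-one (C5 epimers) | C[C@@H]1CC=C2[C@@H](CCC[C@@]2(C)CC[C@@]3(C)C(=O)C(C(C)(C)O)CC[C@@H]3C)[C@]1(C)Cc1cc(OC)ccc1OC
F5 | step 15 | (2R,3S)-2-[2-(Dec)ethyl]-2,3-dimethyl-6-(propan-2-ylidene)cyclohexan-1-one | C[C@@H]1CC=C2[C@@H](CCC[C@@]2(C)CC[C@@]3(C)C(=O)C(=C(C)C)CC[C@@H]3C)[C@]1(C)Cc1cc(OC)ccc1OC
F6 | step 15 | (2R,3S,6R)-2-[2-(Dec)ethyl]-6-[4-(1,3-dioxolan-2-yl)-2-methylbutan-2-yl]-2,3-dimethylcyclohexan-1-one | C[C@@H]1CC=C2[C@@H](CCC[C@@]2(C)CC[C@@]3(C)C(=O)[C@@H](C(C)(C)CCC4OCCO4)CC[C@@H]3C)[C@]1(C)Cc1cc(OC)ccc1OC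
F7 | step 15 | 4-{(1R,3R,4S)-3-[2-(Dec)ethyl]-3,4-dimethyl-2-oxocyclohexyl}-4-methylpentanal | C[C@@H]1CC=C2[C@@H](CCC[C@@]2(C)CC[C@@]3(C)C(=O)[C@@H](C(C)(C)CCC=O)CC[C@@H]3C)[C@]1(C)Cc1cc(OC)ccc1OC
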